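**Retrosynthetic overview**

1. Labdane numbering is used: ring A = C1–C5 + C10, ring B = C5–C10, gem-dimethyl on C4, angular methyl on C10, side chain C11–C16 on C9. Late disconnections: C8(OH)–CHO from a C8 ketone plus a vinyl anion (then ozonolysis); C12–C13 by sp3–sp2 Negishi coupling with methyl (Z)-3-iodobut-2-enoate; C3–OH from a C3 acetyl group (Baeyer–Villiger).
2. Key disconnection: C3–C4 and C5–C10 of the trans-decalin are cut together in an intramolecular inverse-electron-demand [4+2] transform. The diene is C10=C1–C2=C3 with an acetyl on C3 (a 2,4-dienone), the dienophile is C4=C5 (isopropylidene end), and the tether is C6–C9.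
3. Enabling feature: in ring A the quaternary gem-dimethyl carbon C4 is bonded to the ring-fusion CH (C5), and the quaternary methyl-bearing C10 is separated from oxygenated C3 by C1–C2. C4=C5 is therefore a nucleophilic trisubstituted alkene that gives a tertiary cation at C4, and C10 is the tertiary δ-carbon of a dienone whose α-carbon C3 carries the acetyl as latent 3-OH.
4. The acyclic trienone comes from a Heck reaction (C1–C2) of an (E)-alkenyl iodide with but-3-en-2-one, the iodide from carboalumination of an alkyne, and the alkyne from a syn aldol (C8–C9) of an N-(4-chlorobutanoyl)thiazolidinethione with 5-methylhex-4-enal, which sets C9 and a temporary C8 carbinol.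
5. Ring order: no ring exists before step 8; rings B and A form in that one operation (ring B through C5–C10, ring A completed through C3–C4).

Key step: step 8

Remark on the chemistry: 5-methylhex-4-enal (4) is taken as a purchasable aldehyde; otherwise it is one Claisen step from 2-methylbut-3-en-2-ol and ethyl vinyl ether. Decalin stereochemistry is described as cis or trans to the C10 methyl.

**Route**

Step 1
Reactants: 1 (R)-4-benzyl-1,3-thiazolidine-2-thione; 2 4-chlorobutanoyl chloride
Product: 3 (R)-1-(4-benzyl-2-thioxo-1,3-thiazolidin-3-yl)-4-chlorobutan-1-one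
Conditions: Et3N, DMAP (cat.), CH2Cl2, 0 °C to rt
Reagents that add atoms: none
Why: N-acylation of the thiazolidinethione by the acid chloride attaches the chiral auxiliary to the C9–C12 unit without forming a stereocentre.

Step 2
Reactants: 3 N-(4-chlorobutanoyl)thiazolidinethione; 4 5-methylhex-4-enal
Product: 5 (2R,3S)-1-[(R)-4-benzyl-2-thioxo-1,3-thiazolidin-3-yl]-2-(2-chloroethyl)-3-hydroxy-7-methyloct-6-en-1-one
Conditions: TiCl4 (1.05 equiv), i-Pr2NEt (1.1 equiv), N-methylpyrrolidinone (1.1 equiv), CH2Cl2, 0 °C; then 4, −78 to 0 °C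
Reagents that add atoms: none
Why: Titanium-mediated Evans-type syn aldol reaction of the N-acylthiazolidinethione, in which the Z-enolate reacts through a closed chair transition state on the face left open by the benzyl group, should set C9 and the temporary C8 carbinol as the syn pair.

Step 3
Reactants: 5 syn aldol adduct
Product: 6 (2R,3S)-1-[(R)-4-benzyl-2-thioxo-1,3-thiazolidin-3-yl]-3-[(tert-butyldimethylsilyl)oxy]-2-(2-chloroethyl)-7-methyloct-6-en-1-one
Conditions: TBSOTf, 2,6-lutidine, CH2Cl2, −78 to 0 °C
Reagents that add atoms: tert-butyldimethylsilyl triflate, CC(C)(C)[Si](C)(C)OS(=O)(=O)C(F)(F)F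
Why: Silylation of the secondary alcohol blocks retro-aldol cleavage and carries the C8 oxygen through the Lewis-acidic steps.

Step 4
Reactants: 6 silylated aldol adduct
Product: 7 (2R,3S)-3-[(tert-butyldimethylsilyl)oxy]-2-(2-chloroethyl)-7-methyloct-6-enal
Conditions: i-Bu2AlH (2 equiv), CH2Cl2, −78 °C; Rochelle salt work-up
Reagents that add atoms: none
Why: N-acylthiazolidinethiones are reduced by i-Bu2AlH directly to aldehydes through a stable tetrahedral aluminium adduct, so the auxiliary is removed in one step without touching C9 or the alkyl chloride.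

Step 5
Reactants: 7 aldehyde
Product: 8 (3S,4S)-4-[(tert-butyldimethylsilyl)oxy]-3-(2-chloroethyl)-8-methylnon-7-en-1-yne
Conditions: dimethyl (1-diazo-2-oxopropyl)phosphonate, K2CO3, MeOH, 0 °C to rt
Reagents that add atoms: dimethyl (1-diazo-2-oxopropyl)phosphonate, COP(=O)(OC)C(=[N+]=[N-])C(C)=O
Why: Seyferth–Gilbert homologation with the Ohira–Bestmann reagent turns the aldehyde into the terminal alkyne C10≡C1 under carbonate conditions that should leave the α-stereocentre C9 and the β-silyloxy group intact.

Step 6
Reactants: 8 alkyne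
Product: 10 (1E,3S,4S)-4-[(tert-butyldimethylsilyl)oxy]-3-(2-chloroethyl)-1-iodo-2,8-dimethylnona-1,7-diene, via alkenyl dimethylalane 9 (not isolated)
Conditions: Me3Al (3 equiv), Cp2ZrCl2 (0.3 equiv), H2O (1 equiv), CH2Cl2, −20 °C; then iodine, THF, −20 to 0 °C
Reagents that add atoms: trimethylaluminium, C[Al](C)C; iodine, [I][I]
Why: Zirconium-catalysed Negishi carboalumination adds methyl and aluminium syn across the terminal alkyne with methyl on the internal carbon, and iodinolysis with retention fixes the (E)-C10=C1 geometry and installs the C10 methyl.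

Step 7
Reactants: 10 (E)-alkenyl iodide; 11 but-3-en-2-one
Product: 12 (3E,5E,7S,8S)-8-[(tert-butyldimethylsilyl)oxy]-7-(2-chloroethyl)-6,12-dimethyltrideca-3,5,11-trien-2-one
Conditions: Pd(OAc)2 (10 mol%), K2CO3, Bu4NCl, DMF, rt to 40 °C
Reagents that add atoms: none
Why: Heck reaction of the alkenyl iodide with the enone (syn insertion, syn β-hydride elimination) should give the E enone with retention at C10=C1, so the complete (E,E)-dienone C10=C1–C2=C3–acetyl is assembled in one step.

Step 8
Reactants: 12 (3E,5E)-trienone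
Product: 13 3-acetyl-8-(tert-butyldimethylsilyloxy)-9-(2-chloroethyl)-4,4,10-trimethyl-trans-decal-1-ene (acetyl and silyloxy trans to the C10 methyl; chloroethyl cis to it)
Conditions: MeAlCl2 (1.5 equiv), CH2Cl2 (0.01 M), −78 to −20 °C; then aq. NaHCO3
Reagents that add atoms: none
Why: Proposed new method: MeAlCl2 binds the ketone of the s-cis (3E,5E)-dienone and makes its tertiary δ-carbon C10 the electrophilic terminus of an inverse-electron-demand diene, so that the CH end (C5) of the isopropylidene alkene attacks C10 through a chair-like six-membered transition state while the tertiary cationic character building up at C4 is quenched by C3, the α-carbon of the developing aluminium dienolate, in one highly asynchronous suprafacial [4+2] event that leaves the C1=C2 alkene. The closest known reaction types are the Lewis-acid-catalysed type 1 intramolecular Diels–Alder reaction of 1,7,9-decatrienones and the alkylaluminium-halide-promoted conjugate addition of unactivated alkenes and allylsilanes to enones and dienones through zwitterions; their union on an unactivated trisubstituted dienophile is the unproven element. Ring B closes by the C5–C10 bond as a 6-exo attack within the chair-like C6–C9 tether, and ring A is the cyclohexene of the cycloaddition, completed by six-membered closure of the dienolate carbon C3 onto the tertiary centre C4. C10 (quaternary) and C5 are set by the (E)-C10=C1 geometry in the chair (methyl axial, hence trans ring fusion), their absolute sense by the C9 chloroethyl and C8 silyloxy groups, which both sit equatorial on the tether and select one diene face, and C3 follows from the (E)-C2=C3 geometry (acetyl trans to the angular methyl) and is corrected in step 9. The step needs C3–C4 closure to win over [2+2] closure at C1, proton loss from the cationic centre (ene-type product) and 1,2-shifts, which the strain-free six-membered collapse, the low temperature, the reversibility of the first bond and the proton-scavenging methylaluminium reagent are meant to secure.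

Step 9
Reactants: 13 octalin methyl ketone
Product: 15 equatorial 3-acetyl decalin (acetyl cis to the C10 methyl), via axial 3-acetyl decalin 14 (not isolated)
Conditions: H2 (1 atm), 10% Pd/C, EtOAc–MeOH, rt; filter; then NaOMe (0.5 equiv), MeOH, rt
Reagents that add atoms: none
Why: Heterogeneous hydrogenation saturates the only C=C bond, and base equilibration through the enolate then moves the acetyl group at the enolisable C3 to the favoured equatorial position, cis to the angular methyl.

Step 10
Reactants: 15 equatorial methyl ketone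
Product: 16 3-acetoxy-8-(tert-butyldimethylsilyloxy)-9-(2-chloroethyl)-4,4,10-trimethyl-trans-decalin (acetoxy cis to the C10 methyl)
Conditions: mCPBA (3 equiv), NaHCO3, CH2Cl2, rt to 40 °C
Reagents that add atoms: 3-chloroperbenzoic acid, OOC(=O)c1cccc(Cl)c1
Why: In the Baeyer–Villiger oxidation the secondary ring carbon migrates in preference to methyl and with retention, so the equatorial acetyl becomes the equatorial 3-acetate, which also protects the 3-OH for the following steps.

Step 11
Reactants: 16 chloroethyl acetate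
Product: 17 3-acetoxy-8-(tert-butyldimethylsilyloxy)-9-(2-iodoethyl)-4,4,10-trimethyl-trans-decalin
Conditions: NaI (5 equiv), butan-2-one, 80 °C
Reagents that add atoms: sodium iodide, [Na+].[I-]
Why: Finkelstein exchange at the unhindered primary carbon C12 is driven by precipitation of NaCl and gives the iodide needed for zinc insertion.

Step 12
Reactants: 18 methyl but-2-ynoate
Product: 19 methyl (Z)-3-iodobut-2-enoate
Conditions: NaI, AcOH, 110 °C
Reagents that add atoms: sodium iodide, [Na+].[I-]
Why: Conjugate hydroiodination of the ynoate with iodide in acetic acid proceeds by anti addition and should give the Z β-iodoenoate, which carries C13–C16 with the required geometry.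

Step 13
Reactants: 17 primary iodide; 19 methyl (Z)-3-iodobut-2-enoate
Product: 21 methyl (Z)-5-[3-acetoxy-8-(tert-butyldimethylsilyloxy)-4,4,10-trimethyl-trans-decalin-9-yl]-3-methylpent-2-enoate, via alkylzinc iodide 20 (not isolated)
Conditions: Zn dust (activated with BrCH2CH2Br and Me3SiCl), DMA, 40 °C; then 19, Pd(PPh3)4 (5 mol%), THF–DMA, rt to 40 °C
Reagents that add atoms: none
Why: sp3–sp2 Negishi coupling of the ester-tolerant primary alkylzinc iodide with the β-iodoenoate forms C12–C13 with retention of the Z geometry.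

Step 14
Reactants: 21 silyl ether
Product: 22 methyl (Z)-5-[3-acetoxy-8-hydroxy-4,4,10-trimethyl-trans-decalin-9-yl]-3-methylpent-2-enoate
Conditions: HF·pyridine, pyridine, THF, 0 °C to rt
Reagents that add atoms: none
Why: Fluoride-driven cleavage of the secondary silyl ether under buffered acidic conditions should spare the acetate and the Z enoate.

Step 15
Reactants: 22 secondary alcohol
Product: 23 methyl (Z)-5-[3-acetoxy-4,4,10-trimethyl-8-oxo-trans-decalin-9-yl]-3-methylpent-2-enoate
Conditions: Dess–Martin periodinane, NaHCO3, CH2Cl2, rt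
Reagents that add atoms: none
Why: Dess–Martin oxidation gives the C8 ketone under neutral conditions, and the adjacent C9 already holds its side chain in the thermodynamically preferred equatorial position.

Step 16
Reactants: 23 C8 ketone
Product: 24 methyl (Z)-5-[3-acetoxy-8-hydroxy-4,4,10-trimethyl-8-vinyl-trans-decalin-9-yl]-3-methylpent-2-enoate (8-OH cis to the C10 methyl)
Conditions: CH2=CHMgBr (2 equiv), anhydrous CeCl3 (2 equiv), THF, −78 °C; then H2O
Reagents that add atoms: vinylmagnesium bromide, C=C[Mg]Br
Why: The weakly basic vinylcerium reagent adds to the ketone in preference to the esters and without enolisation, and the axial C10 methyl blocks the axial trajectory, so equatorial attack should set C8 with the hydroxyl axial and cis to that methyl.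

Step 17
Reactants: 24 acetate
Product: 25 methyl (Z)-5-[3,8-dihydroxy-4,4,10-trimethyl-8-vinyl-trans-decalin-9-yl]-3-methylpent-2-enoate
Conditions: K2CO3, MeOH, rt
Reagents that add atoms: none
Why: Methanolysis removes the acetate, while the methyl ester is degenerate toward methoxide and the β,β-disubstituted enoate is a poor Michael acceptor.

Step 18
Reactants: 25 vinyl diol
Product: 26 CNP0135080.1 (target)
Conditions: O3 (1 equiv, TLC control), CH2Cl2–MeOH, −78 °C; then Me2S, −78 °C to rt
Reagents that add atoms: ozone, [O-][O+]=O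
Why: Ozonolysis with reductive work-up cleaves the electron-richer monosubstituted vinyl group much faster than the conjugated trisubstituted enoate and unveils the C17 aldehyde without touching any stereocentre.

**Compound list**

1 | (R)-4-benzyl-1,3-thiazolidine-2-thione | S=C1N[C@H](Cc2ccccc2)CS1 | starting material
2 | 4-chlorobutanoyl chloride | ClCCCC(Cl)=O | starting material
3 | (R)-1-(4-benzyl-2-thioxo-1,3-thiazolidin-3-yl)-4-chlorobutan-1-one | O=C(CCCCl)N1C(=S)SC[C@H]1Cc1ccccc1 | intermediate
4 | 5-methylhex-4-enal | CC(C)=CCCC=O | starting material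
5 | (2R,3S)-1-[(R)-4-benzyl-2-thioxo-1,3-thiazolidin-3-yl]-2-(2-chloroethyl)-3-hydroxy-7-methyloct-6-en-1-one (syn aldol adduct) | O=C([C@H](CCCl)[C@@H](O)CCC=C(C)C)N1C(=S)SC[C@H]1Cc1ccccc1 | intermediate
6 | (2R,3S)-1-[(R)-4-benzyl-2-thioxo-1,3-thiazolidin-3-yl]-3-[(tert-butyldimethylsilyl)oxy]-2-(2-chloroethyl)-7-methyloct-6-en-1-one | O=C([C@H](CCCl)[C@@H](O[Si](C)(C)C(C)(C)C)CCC=C(C)C)N1C(=S)SC[C@H]1Cc1ccccc1 | intermediate
7 | (2R,3S)-3-[(tert-butyldimethylsilyl)oxy]-2-(2-chloroethyl)-7-methyloct-6-enal | O=C[C@H](CCCl)[C@@H](O[Si](C)(C)C(C)(C)C)CCC=C(C)C | intermediate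
8 | (3S,4S)-4-[(tert-butyldimethylsilyl)oxy]-3-(2-chloroethyl)-8-methylnon-7-en-1-yne | C#C[C@H](CCCl)[C@@H](O[Si](C)(C)C(C)(C)C)CCC=C(C)C | intermediate
9 | dimethyl[(1E,3S,4S)-4-[(tert-butyldimethylsilyl)oxy]-3-(2-chloroethyl)-2,8-dimethylnona-1,7-dien-1-yl]alane | C[Al](C)/C=C(\C)[C@H](CCCl)[C@@H](O[Si](C)(C)C(C)(C)C)CCC=C(C)C | intermediate
10 | (1E,3S,4S)-4-[(tert-butyldimethylsilyl)oxy]-3-(2-chloroethyl)-1-iodo-2,8-dimethylnona-1,7-diene | I/C=C(\C)[C@H](CCCl)[C@@H](O[Si](C)(C)C(C)(C)C)CCC=C(C)C | intermediate
11 | but-3-en-2-one | CC(=O)C=C | starting material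
12 | (3E,5E,7S,8S)-8-[(tert-butyldimethylsilyl)oxy]-7-(2-chloroethyl)-6,12-dimethyltrideca-3,5,11-trien-2-one | CC(=O)/C=C/C=C(\C)[C@H](CCCl)[C@@H](O[Si](C)(C)C(C)(C)C)CCC=C(C)C | intermediate
13 | 3-acetyl-8-(tert-butyldimethylsilyloxy)-9-(2-chloroethyl)-4,4,10-trimethyl-trans-decal-1-ene; acetyl and silyloxy trans to the C10 methyl, chloroethyl cis to it, H-5 trans to it | ClCC[C@H]1[C@]2(C)C=C[C@H](C(C)=O)C(C)(C)[C@H]2CC[C@@H]1O[Si](C)(C)C(C)(C)C | intermediate
14 | saturated decalin of 13 with the acetyl still trans to the C10 methyl (axial) | ClCC[C@H]1[C@]2(C)CC[C@H](C(C)=O)C(C)(C)[C@H]2CC[C@@H]1O[Si](C)(C)C(C)(C)C | intermediate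
15 | 3-acetyl-8-(tert-butyldimethylsilyloxy)-9-(2-chloroethyl)-4,4,10-trimethyl-trans-decalin; acetyl cis to the C10 methyl (equatorial) | ClCC[C@H]1[C@]2(C)CC[C@@H](C(C)=O)C(C)(C)[C@H]2CC[C@@H]1O[Si](C)(C)C(C)(C)C | intermediate
16 | 3-acetoxy-8-(tert-butyldimethylsilyloxy)-9-(2-chloroethyl)-4,4,10-trimethyl-trans-decalin; acetoxy cis to the C10 methyl | ClCC[C@H]1[C@]2(C)CC[C@@H](OC(C)=O)C(C)(C)[C@H]2CC[C@@H]1O[Si](C)(C)C(C)(C)C | intermediate
17 | 3-acetoxy-8-(tert-butyldimethylsilyloxy)-9-(2-iodoethyl)-4,4,10-trimethyl-trans-decalin | ICC[C@H]1[C@]2(C)CC[C@@H](OC(C)=O)C(C)(C)[C@H]2CC[C@@H]1O[Si](C)(C)C(C)(C)C | intermediate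
18 | methyl but-2-ynoate | CC#CC(=O)OC | starting material
19 | methyl (Z)-3-iodobut-2-enoate | COC(=O)/C=C(/C)I | intermediate
20 | alkylzinc iodide from 17 (zinc on C12) | I[Zn]CC[C@H]1[C@]2(C)CC[C@@H](OC(C)=O)C(C)(C)[C@H]2CC[C@@H]1O[Si](C)(C)C(C)(C)C | intermediate
21 | methyl (Z)-5-[3-acetoxy-8-(tert-butyldimethylsilyloxy)-4,4,10-trimethyl-trans-decalin-9-yl]-3-methylpent-2-enoate | COC(=O)/C=C(/C)CC[C@H]1[C@]2(C)CC[C@@H](OC(C)=O)C(C)(C)[C@H]2CC[C@@H]1O[Si](C)(C)C(C)(C)C | intermediate
22 | methyl (Z)-5-[3-acetoxy-8-hydroxy-4,4,10-trimethyl-trans-decalin-9-yl]-3-methylpent-2-enoate; 8-OH trans to the C10 methyl | COC(=O)/C=C(/C)CC[C@H]1[C@]2(C)CC[C@@H](OC(C)=O)C(C)(C)[C@H]2CC[C@@H]1O | intermediate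
23 | methyl (Z)-5-[3-acetoxy-4,4,10-trimethyl-8-oxo-trans-decalin-9-yl]-3-methylpent-2-enoate | COC(=O)/C=C(/C)CC[C@H]1[C@]2(C)CC[C@@H](OC(C)=O)C(C)(C)[C@H]2CCC1=O | intermediate
24 | methyl (Z)-5-[3-acetoxy-8-hydroxy-4,4,10-trimethyl-8-vinyl-trans-decalin-9-yl]-3-methylpent-2-enoate; 8-OH cis to the C10 methyl, vinyl trans to it | COC(=O)/C=C(/C)CC[C@H]1[C@]2(C)CC[C@@H](OC(C)=O)C(C)(C)[C@H]2CC[C@]1(O)C=C | intermediate
25 | methyl (Z)-5-[3,8-dihydroxy-4,4,10-trimethyl-8-vinyl-trans-decalin-9-yl]-3-methylpent-2-enoate | COC(=O)/C=C(/C)CC[C@H]1[C@]2(C)CC[C@@H](O)C(C)(C)[C@H]2CC[C@]1(O)C=C | intermediate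
26 | CNP0135080.1, methyl (13Z)-3,8-dihydroxy-17-oxolabd-13-en-15-oate of the ent-labdane series; 3-OH, 8-OH and the C9 side chain cis to the C10 methyl, H-5 and the 8-CHO trans to it | COC(=O)/C=C(/C)CC[C@H]1[C@]2(C)CC[C@@H](O)C(C)(C)[C@H]2CC[C@]1(O)C=O | target

**Step count and risks**

Total step count: 18. Longest linear sequence: 17 (steps 1–11 and 13–18; step 12 prepares the coupling partner 19).

Steps most likely to fail:

Step 8. The zwitterion-like pathway may leak into proton transfer (ene-type product), 1,2-shifts or [2+2] closure, or the chair may give way to a boat and a cis ring fusion. The fallback uses known chemistry, starts from 12 and returns at 13. It activates the isopropylidene end as a conventional dienophile. Allylic oxidation of its E-methyl group (cat. SeO2, t-BuOOH, CH2Cl2; the electron-poor dienone should be inert) would give the (E)-allylic alcohol F1, and MnO2 the (E)-2-methyl-2-enal F2. A thermal type 1 intramolecular Diels–Alder reaction of this doubly activated triene (toluene, 150 °C, BHT; or Me2AlCl at low temperature), endo for the formyl group, should give the trans-fused 4-formyl adduct F3. Selective condensation of the aldehyde with TsNHNH2 would give the tosylhydrazone F4, and catecholborane followed by NaOAc would reduce the formyl carbon to the second C4 methyl and deliver 13.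

Step 16. The hindered C8 ketone may enolise, the reagent may attack an ester, or facial selectivity may be poor. The fallback starts from 23 and returns at 26, bringing C17 in as a sulfur ylide instead of a vinyl metal. Corey–Chaykovsky epoxidation (Me3S+ I−, KHMDS, THF, −10 °C; equatorial attack) would give the spiro-epoxide F5 with oxygen cis to the C10 methyl. Opening at the primary carbon with CsOAc (DMF, 80 °C) would give the C17 acetate F6, and K2CO3/MeOH the triol F7. TEMPO/PhI(OAc)2 would then oxidise only the primary alcohol and give 26.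

Step 10. Peracid addition to the hindered ketone may be slow, and any C3 epimer left from step 9 would be carried through. The fallback starts from 15 and returns at 16, degrading the acetyl group to a C3 ketone. The more substituted trimethylsilyl enol ether F8 (Me3SiCl, NaI, Et3N, MeCN) would be cleaved by ozone (then Me2S) to the 3-ketone F9. NaBH4 should deliver hydride from the less hindered face and give the equatorial alcohol F10, whatever the C3 configuration of 15 was. Ac2O, pyridine and DMAP would then give 16.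

Further compounds
F1 | step 8 | (3E,5E,7S,8S,11E)-8-[(tert-butyldimethylsilyl)oxy]-7-(2-chloroethyl)-13-hydroxy-6,12-dimethyltrideca-3,5,11-trien-2-one | CC(=O)/C=C/C=C(\C)[C@H](CCCl)[C@@H](O[Si](C)(C)C(C)(C)C)CC/C=C(\C)CO
F2 | step 8 | (2E,6S,7S,8E,10E)-6-[(tert-butyldimethylsilyl)oxy]-7-(2-chloroethyl)-2,8-dimethyl-12-oxotrideca-2,8,10-trienal | CC(=O)/C=C/C=C(\C)[C@H](CCCl)[C@@H](O[Si](C)(C)C(C)(C)C)CC/C=C(\C)C=O
F3 | step 8 | 4-formyl analogue of 13 (C4 carries CH3 and CHO; CHO, acetyl and silyloxy trans to the C10 methyl) | ClCC[C@H]1[C@]2(C)C=C[C@H](C(C)=O)[C@](C)(C=O)[C@H]2CC[C@@H]1O[Si](C)(C)C(C)(C)C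
F4 | step 8 | (E)-tosylhydrazone of the formyl group of F3 | ClCC[C@H]1[C@]2(C)C=C[C@H](C(C)=O)[C@](C)(/C=N/NS(=O)(=O)c3ccc(C)cc3)[C@H]2CC[C@@H]1O[Si](C)(C)C(C)(C)C
F5 | step 16 | 8,17-spiro-epoxide of 23 (epoxide oxygen cis to the C10 methyl) | COC(=O)/C=C(/C)CC[C@H]1[C@]2(C)CC[C@@H](OC(C)=O)C(C)(C)[C@H]2CC[C@]1(O3)C3
F6 | step 16 | methyl (Z)-5-[3-acetoxy-8-(acetoxymethyl)-8-hydroxy-4,4,10-trimethyl-trans-decalin-9-yl]-3-methylpent-2-enoate | COC(=O)/C=C(/C)CC[C@H]1[C@]2(C)CC[C@@H](OC(C)=O)C(C)(C)[C@H]2CC[C@]1(O)COC(C)=O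
F7 | step 16 | methyl (Z)-5-[3,8-dihydroxy-8-(hydroxymethyl)-4,4,10-trimethyl-trans-decalin-9-yl]-3-methylpent-2-enoate | COC(=O)/C=C(/C)CC[C@H]1[C@]2(C)CC[C@@H](O)C(C)(C)[C@H]2CC[C@]1(O)CO
F8 | step 10 | trimethylsilyl enol ether of 15 with the C3=C(OSiMe3)CH3 double bond exocyclic to ring A (E isomer drawn) | ClCC[C@H]1[C@]2(C)CC/C(=C(/C)O[Si](C)(C)C)C(C)(C)[C@H]2CC[C@@H]1O[Si](C)(C)C(C)(C)C
F9 | step 10 | 8-(tert-butyldimethylsilyloxy)-9-(2-chloroethyl)-4,4,10-trimethyl-trans-decalin-3-one | ClCC[C@H]1[C@]2(C)CCC(=O)C(C)(C)[C@H]2CC[C@@H]1O[Si](C)(C)C(C)(C)C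
F10 | step 10 | 8-(tert-butyldimethylsilyloxy)-9-(2-chloroethyl)-4,4,10-trimethyl-trans-decalin-3-ol (3-OH cis to the C10 methyl) | ClCC[C@H]1[C@]2(C)CC[C@@H](O)C(C)(C)[C@H]2CC[C@@H]1O[Si](C)(C)C(C)(C)C
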